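The target is cut across its furan ring: the ring B–ring C carbon–carbon bond and the bond from the furan oxygen to ring C. Ring B carries that furan oxygen para to the dioxin oxygen lying between two oxygenated carbons, which is the substitution pattern of a 2-aryloxy-6-methoxy-1,4-benzoquinone with a free CH, and ring C is an intact phloroglucinol. Acid-promoted C-arylation of quinone 13 by phloroglucinol followed by cyclodehydration therefore builds both bonds and the furan in one operation. Quinone 13 already holds brominated ring A and ring D; its 2,6-pattern is fixed by Teuber oxidation of a phenol. Copper-mediated dioxin closure and global demethylation finish the synthesis.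

Key step: step 8

Remark on the chemistry: the target has no stereocentre. Ring A is brominated before ring D is attached, because a 3,5-dimethoxyphenoxy ring would take up electrophilic bromine first. The quinone is made by oxidising a phenol, because substitution on a 2-bromo-6-methoxyquinone could follow an ipso or a cine path. Compounds 7, 9 and 14 are taken as purchasable.

Step 1
Reactants: 1 1,3-dimethoxybenzene
Product: 3 4,6-dimethoxybenzene-1,3-dicarbaldehyde, via 2,4-dimethoxybenzaldehyde 2 (not isolated)
Conditions: Cl2CHOMe (4 equiv), TiCl4 (4 equiv), CH2Cl2, 0 °C to rt; aq. HCl work-up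
Reagents that add atoms: dichloromethyl methyl ether, COC(Cl)Cl; water, O
Why: Rieche formylation (electrophilic aromatic substitution by the TiCl4-activated chloromethyl ether) enters para to one methoxy and ortho to the other, and the second formyl group goes to the 5-position of 2, which both methoxy groups still activate, so hydrolytic work-up should give the 4,6-dimethoxy dialdehyde.

Step 2
Reactants: 3 4,6-dimethoxybenzene-1,3-dicarbaldehyde
Product: 5 4,6-dimethoxybenzene-1,3-diol, via 4,6-dimethoxy-1,3-phenylene diformate 4 (not isolated)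
Conditions: mCPBA (2.5 equiv), CH2Cl2, rt; then K2CO3 (cat.), MeOH, rt, N2
Reagents that add atoms: 3-chloroperoxybenzoic acid (mCPBA), OOC(=O)c1cccc(Cl)c1
Why: Baeyer–Villiger oxidation with migration of the electron-rich aryl group turns each formyl group into a formate, and base-catalysed methanolysis then frees the symmetric resorcinol.

Step 3
Reactants: 5 4,6-dimethoxybenzene-1,3-diol
Product: 6 2-bromo-4,6-dimethoxybenzene-1,3-diol
Conditions: NBS (1.0 equiv), i-Pr2NH (10 mol%), CH2Cl2, −78 °C to 0 °C
Reagents that add atoms: N-bromosuccinimide, O=C1CCC(=O)N1Br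
Why: Amine-catalysed electrophilic bromination by NBS goes ortho to free hydroxyl, and C-2 is ortho to both hydroxyls whereas the only other free position, C-5, sits between two methoxy groups; at this stage no ring D is present to compete.

Step 4
Reactants: 6 2-bromo-4,6-dimethoxybenzene-1,3-diol; 7 (3,5-dimethoxyphenyl)boronic acid
Product: 8 2-bromo-3-(3,5-dimethoxyphenoxy)-4,6-dimethoxyphenol
Conditions: 6 (2 equiv), 7 (1 equiv, in portions), Cu(OAc)2 (1 equiv), pyridine (5 equiv), 4 Å MS, CH2Cl2, dry air, rt
Reagents that add atoms: none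
Why: Chan–Lam oxidative O-arylation (aryl transfer from boron to a copper phenoxide, C–O reductive elimination, air as terminal oxidant) runs at room temperature, tolerates phenols flanked by halogen and alkoxy groups and leaves the aryl bromide untouched, while the excess of symmetric diol should favour the mono-ether and allow recovery of 6.

Step 5
Reactants: 8 2-bromo-3-(3,5-dimethoxyphenoxy)-4,6-dimethoxyphenol; 9 2-fluoro-6-methoxybenzaldehyde
Product: 10 2-[2-bromo-3-(3,5-dimethoxyphenoxy)-4,6-dimethoxyphenoxy]-6-methoxybenzaldehyde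
Conditions: 9 (1.3 equiv), Cs2CO3 (1.5 equiv), DMSO, 100 °C, N2
Reagents that add atoms: none
Why: Nucleophilic aromatic substitution (addition–elimination through a Meisenheimer adduct) of the ortho-formyl-activated fluoride by the cesium phenoxide of 8 is standard for 2-fluorobenzaldehydes and puts the ring A ether and the methoxy group on either side of the formyl carbon, so the later quinone can only be the 2-aryloxy-6-methoxy isomer.

Step 6
Reactants: 10 2-[2-bromo-3-(3,5-dimethoxyphenoxy)-4,6-dimethoxyphenoxy]-6-methoxybenzaldehyde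
Product: 12 2-[2-bromo-3-(3,5-dimethoxyphenoxy)-4,6-dimethoxyphenoxy]-6-methoxyphenol, via aryl formate 11 (not isolated)
Conditions: mCPBA (1.3 equiv), CH2Cl2, 0 °C to rt; then K2CO3 (cat.), MeOH, rt
Reagents that add atoms: 3-chloroperoxybenzoic acid (mCPBA), OOC(=O)c1cccc(Cl)c1
Why: Baeyer–Villiger oxidation of the 2,6-dioxygenated benzaldehyde (migration of the electron-rich aryl) should give formate 11, whose mild methanolysis frees the phenol without touching the aryl ethers or the bromide.

Step 7
Reactants: 12 2-[2-bromo-3-(3,5-dimethoxyphenoxy)-4,6-dimethoxyphenoxy]-6-methoxyphenol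
Product: 13 2-[2-bromo-3-(3,5-dimethoxyphenoxy)-4,6-dimethoxyphenoxy]-6-methoxy-1,4-benzoquinone
Conditions: (KSO3)2NO (Fremy's salt, 2.5 equiv), KH2PO4, acetone/H2O, rt
Reagents that add atoms: potassium nitrosodisulfonate, [K+].[K+].[O]N(S(=O)(=O)[O-])S(=O)(=O)[O-]
Why: Teuber oxidation, in which the nitroxyl radical abstracts the phenolic hydrogen and a second equivalent delivers oxygen to the free para carbon, can only give the para-quinone because both ortho positions carry ether groups, and rings A and D lack a free hydroxyl and are not attacked.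

Step 8
Reactants: 13 2-[2-bromo-3-(3,5-dimethoxyphenoxy)-4,6-dimethoxyphenoxy]-6-methoxy-1,4-benzoquinone; 14 phloroglucinol
Product: 16 1-[2-bromo-3-(3,5-dimethoxyphenoxy)-4,6-dimethoxyphenoxy]-3-methoxydibenzofuran-2,7,9-triol, via aryl hydroquinone 15 (not isolated)
Conditions: 14 (4 equiv), TsOH·H2O (20 mol%), AcOH/THF, 25 °C then 60 °C, argon, slow addition of 13
Reagents that add atoms: none
Why: Brønsted acid activates the quinone and phloroglucinol adds through carbon to C-3, the CH beside the aryloxy-bearing C-2, after which enolisation gives aryl hydroquinone 15; this is the known acid-catalysed arylation of 1,4-benzoquinones by phloroglucinol or resorcinols that ends in hydroxydibenzofurans. The C-4 hydroxyl of 15, ortho to the new biaryl bond, then attacks the carbonyl carbon of the protonated keto tautomer of the trihydroxyphenyl ring (5-exo-trig) and loss of water aromatises the furan, so the ring B–ring C bond, the furan O–C bond and the furan ring arise in one flask. No stereocentre is created. The step needs attack at C-3 and not at C-5 or ipso at C-2 or C-6: aryloxy, made still poorer by the ortho bromine and the twist of ring A, is a weaker π-donor than methoxy, so the C-2/C-3 enone is the more electrophilic, and acid in a weakly nucleophilic medium favours carbon attack at CH over exchange of the ether groups. Excess phloroglucinol and slow addition of 13 should keep ring D and product 16 from acting as competing nucleophiles and limit oxidation of 15 by unreacted quinone. Since the C-1 carbonyl between the two ether-bearing carbons is left as the only free ring B hydroxyl, next to the ring A ether, the later dioxin closure has a single possible sense.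

Step 9
Reactants: 16 1-[2-bromo-3-(3,5-dimethoxyphenoxy)-4,6-dimethoxyphenoxy]-3-methoxydibenzofuran-2,7,9-triol
Product: 17 dioxin-closed pentamethyl ether of the target (3-methoxydibenzofuran-7,9-diol whose O-1 and O-2 are bridged by the 3-(3,5-dimethoxyphenoxy)-4,6-dimethoxybenzene-1,2-diyl unit of ring A, O-1 on ring A C-1 and O-2 on ring A C-2)
Conditions: CuI (1 equiv), Cs2CO3 (4 equiv), pyridine, 115 °C, 5 mM, argon
Reagents that add atoms: none
Why: Intramolecular Ullmann diaryl ether synthesis, in which the cesium phenoxide of the 2-hydroxyl, held next to the ring A bromide by the existing ether bridge, displaces bromide at copper to close the six-membered 1,4-dioxin, should be favoured over intermolecular coupling of the ring C phenoxides by high dilution and by the hindered, electron-rich nature of the bromide.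

Step 10
Reactants: 17 dioxin-closed pentamethyl ether of the target
Product: 18 target CNP0256302.0 (the heptaphenol obtained by cleaving all five methyl ethers of 17)
Conditions: BBr3 (15 equiv), CH2Cl2, −78 °C to rt; then H2O
Reagents that add atoms: none
Why: Lewis acid-mediated cleavage of aryl methyl ethers (O–B complexation, bromide attack on methyl) should remove all five methyl groups, while the diaryl ether, dioxin and furan C–O bonds offer no alkyl carbon for bromide and survive.

Compound list
1 | 1,3-dimethoxybenzene | COc1cccc(OC)c1 | starting material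
2 | 2,4-dimethoxybenzaldehyde | COc1ccc(C=O)c(OC)c1 | intermediate (not isolated)
3 | 4,6-dimethoxybenzene-1,3-dicarbaldehyde | COc1cc(OC)c(C=O)cc1C=O | intermediate
4 | 4,6-dimethoxy-1,3-phenylene diformate | COc1cc(OC)c(OC=O)cc1OC=O | intermediate (not isolated)
5 | 4,6-dimethoxybenzene-1,3-diol | COc1cc(OC)c(O)cc1O | intermediate
6 | 2-bromo-4,6-dimethoxybenzene-1,3-diol | COc1cc(OC)c(O)c(Br)c1O | intermediate
7 | (3,5-dimethoxyphenyl)boronic acid | COc1cc(OC)cc(B(O)O)c1 | starting material
8 | 2-bromo-3-(3,5-dimethoxyphenoxy)-4,6-dimethoxyphenol | COc1cc(OC)c(Oc2cc(OC)cc(OC)c2)c(Br)c1O | intermediate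
9 | 2-fluoro-6-methoxybenzaldehyde | COc1cccc(F)c1C=O | starting material
10 | 2-[2-bromo-3-(3,5-dimethoxyphenoxy)-4,6-dimethoxyphenoxy]-6-methoxybenzaldehyde | COc1cccc(Oc2c(OC)cc(OC)c(Oc3cc(OC)cc(OC)c3)c2Br)c1C=O | intermediate
11 | 2-[2-bromo-3-(3,5-dimethoxyphenoxy)-4,6-dimethoxyphenoxy]-6-methoxyphenyl formate | COc1cccc(Oc2c(OC)cc(OC)c(Oc3cc(OC)cc(OC)c3)c2Br)c1OC=O | intermediate (not isolated)
12 | 2-[2-bromo-3-(3,5-dimethoxyphenoxy)-4,6-dimethoxyphenoxy]-6-methoxyphenol | COc1cccc(Oc2c(OC)cc(OC)c(Oc3cc(OC)cc(OC)c3)c2Br)c1O | intermediate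
13 | 2-[2-bromo-3-(3,5-dimethoxyphenoxy)-4,6-dimethoxyphenoxy]-6-methoxy-1,4-benzoquinone | COC1=CC(=O)C=C(Oc2c(OC)cc(OC)c(Oc3cc(OC)cc(OC)c3)c2Br)C1=O | intermediate
14 | phloroglucinol (benzene-1,3,5-triol) | Oc1cc(O)cc(O)c1 | starting material
15 | 2-[2-bromo-3-(3,5-dimethoxyphenoxy)-4,6-dimethoxyphenoxy]-6-methoxy-3-(2,4,6-trihydroxyphenyl)benzene-1,4-diol | COc1cc(O)c(-c2c(O)cc(O)cc2O)c(Oc2c(OC)cc(OC)c(Oc3cc(OC)cc(OC)c3)c2Br)c1O | intermediate (not isolated)
16 | 1-[2-bromo-3-(3,5-dimethoxyphenoxy)-4,6-dimethoxyphenoxy]-3-methoxydibenzofuran-2,7,9-triol | COc1cc2oc3cc(O)cc(O)c3c2c(Oc2c(OC)cc(OC)c(Oc3cc(OC)cc(OC)c3)c2Br)c1O | intermediate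
17 | dioxin-closed pentamethyl ether of the target (ring D 3,5-dimethoxy, ring A dimethoxy, ring B methoxy, ring C 7,9-diol free) | COc1cc(OC)cc(Oc2c(OC)cc(OC)c3c2Oc2c(OC)cc4oc5cc(O)cc(O)c5c4c2O3)c1 | intermediate
18 | target CNP0256302.0 (heptaphenol: benzofuran-fused dibenzo-1,4-dioxin carrying a 3,5-dihydroxyphenoxy group on ring A) | Oc1cc(O)cc(Oc2c(O)cc(O)c3c2Oc2c(O)cc4oc5cc(O)cc(O)c5c4c2O3)c1 | target

Total step count: 10. Longest linear sequence: 10 steps (1 to 18).

Steps most likely to fail

Step 8. The arylation may go to the methoxy-flanked CH (C-5), the aryloxy group may be exchanged by ipso attack, or 15 may be oxidised by unreacted 13. The fallback sets out from 8 and comes back at 17; it blocks the competing CH with chlorine from the building-block stage.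
- 2-Chloro-5-fluoroanisole is lithiated between fluorine and methoxy (LiN(iPr)2, THF, −78 °C) and formylated with DMF to give 3-chloro-6-fluoro-2-methoxybenzaldehyde F1.
- SNAr with 8 (Cs2CO3, DMSO, 100 °C) should give 6-[2-bromo-3-(3,5-dimethoxyphenoxy)-4,6-dimethoxyphenoxy]-3-chloro-2-methoxybenzaldehyde F2.
- Baeyer–Villiger oxidation (mCPBA) through the chloro aryl formate F3 and methanolysis should give 6-[2-bromo-3-(3,5-dimethoxyphenoxy)-4,6-dimethoxyphenoxy]-3-chloro-2-methoxyphenol F4.
- Teuber oxidation with (KSO3)2NO should give 5-[2-bromo-3-(3,5-dimethoxyphenoxy)-4,6-dimethoxyphenoxy]-2-chloro-3-methoxy-1,4-benzoquinone F5, whose only CH is the one next to the aryloxy group.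
- Acid-catalysed arylation by phloroglucinol (halogenated quinones are arylated at CH under acid with the halogen retained) should pass through the chloro aryl hydroquinone F6 to 1-[2-bromo-3-(3,5-dimethoxyphenoxy)-4,6-dimethoxyphenoxy]-4-chloro-3-methoxydibenzofuran-2,7,9-triol F7.
- CuI/Cs2CO3 closure onto the ring A bromide, with the aryl chloride inert, should give the ring B chloro derivative of 17 F8.
- Hydrogenolysis of the C–Cl bond (H2, Pd/C, Et3N, MeOH/THF) returns 17.

Step 9. The unprotected ring C phenoxides may couple intermolecularly or be degraded oxidatively at copper instead of the ring closing. The fallback sets out from 16 and comes back at 18; it masks the two ring C hydroxyls first.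
- Alkylation with BnBr (2.1 equiv, K2CO3, acetone) should spare the 2-hydroxyl, which is buttressed between the aryloxy and methoxy groups, and give 7,9-bis(benzyloxy)-1-[2-bromo-3-(3,5-dimethoxyphenoxy)-4,6-dimethoxyphenoxy]-3-methoxydibenzofuran-2-ol F9.
- Ullmann closure as in step 9 should give the 7,9-di-O-benzyl ether of 17 F10.
- BBr3 with pentamethylbenzene as cation scavenger cleaves the benzyl and methyl ethers together to give 18.

Step 4. The electron-rich diol may be oxidised under aerobic copper, the boronic acid may be lost by protodeboronation, or over-arylation may give the bis-ether. The fallback sets out from 6 and comes back at 8.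
- The oxidative coupling is replaced by a redox-neutral Ullmann etherification of 6 (in excess) with purchased 1-iodo-3,5-dimethoxybenzene (CuI, picolinic acid, K3PO4, DMSO, 80 °C, argon).
- The aryl iodide should react well before the flanked, electron-rich ring A bromide.
- New compounds: none F0.

Further compounds
F1 | step 8 | 3-chloro-6-fluoro-2-methoxybenzaldehyde | COc1c(Cl)ccc(F)c1C=O
F2 | step 8 | 6-[2-bromo-3-(3,5-dimethoxyphenoxy)-4,6-dimethoxyphenoxy]-3-chloro-2-methoxybenzaldehyde | COc1c(Cl)ccc(Oc2c(OC)cc(OC)c(Oc3cc(OC)cc(OC)c3)c2Br)c1C=O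
F3 | step 8 | 6-[2-bromo-3-(3,5-dimethoxyphenoxy)-4,6-dimethoxyphenoxy]-3-chloro-2-methoxyphenyl formate | COc1c(Cl)ccc(Oc2c(OC)cc(OC)c(Oc3cc(OC)cc(OC)c3)c2Br)c1OC=O
F4 | step 8 | 6-[2-bromo-3-(3,5-dimethoxyphenoxy)-4,6-dimethoxyphenoxy]-3-chloro-2-methoxyphenol | COc1c(Cl)ccc(Oc2c(OC)cc(OC)c(Oc3cc(OC)cc(OC)c3)c2Br)c1O
F5 | step 8 | 5-[2-bromo-3-(3,5-dimethoxyphenoxy)-4,6-dimethoxyphenoxy]-2-chloro-3-methoxy-1,4-benzoquinone | COC1=C(Cl)C(=O)C=C(Oc2c(OC)cc(OC)c(Oc3cc(OC)cc(OC)c3)c2Br)C1=O
F6 | step 8 | 2-[2-bromo-3-(3,5-dimethoxyphenoxy)-4,6-dimethoxyphenoxy]-5-chloro-6-methoxy-3-(2,4,6-trihydroxyphenyl)benzene-1,4-diol | COc1c(Cl)c(O)c(-c2c(O)cc(O)cc2O)c(Oc2c(OC)cc(OC)c(Oc3cc(OC)cc(OC)c3)c2Br)c1O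
F7 | step 8 | 1-[2-bromo-3-(3,5-dimethoxyphenoxy)-4,6-dimethoxyphenoxy]-4-chloro-3-methoxydibenzofuran-2,7,9-triol | COc1c(Cl)c2oc3cc(O)cc(O)c3c2c(Oc2c(OC)cc(OC)c(Oc3cc(OC)cc(OC)c3)c2Br)c1O
F8 | step 8 | ring B chloro derivative of 17 (chlorine on the ring B carbon between the methoxy-bearing carbon and the furan oxygen) | COc1cc(OC)cc(Oc2c(OC)cc(OC)c3c2Oc2c(OC)c(Cl)c4oc5cc(O)cc(O)c5c4c2O3)c1
F9 | step 9 | 7,9-bis(benzyloxy)-1-[2-bromo-3-(3,5-dimethoxyphenoxy)-4,6-dimethoxyphenoxy]-3-methoxydibenzofuran-2-ol | COc1cc2oc3cc(OCc4ccccc4)cc(OCc4ccccc4)c3c2c(Oc2c(OC)cc(OC)c(Oc3cc(OC)cc(OC)c3)c2Br)c1O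
F10 | step 9 | 7,9-di-O-benzyl ether of 17 | COc1cc(OC)cc(Oc2c(OC)cc(OC)c3c2Oc2c(OC)cc4oc5cc(OCc6ccccc6)cc(OCc6ccccc6)c5c4c2O3)c1
F0 | step 4 | none | none
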